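The runs were generated by integration with constants of no real substance, and the scatter is random.

At each time of reading, the solid substrate still undissolved tells me how much has gone, and dividing that by the time gives a mean dissolving rate for the whole stretch, the curve replaced by its mean.

| flask | solid substrate | remark | time |
|---|---|---|---|
| grey | 1 M | run made earlier |  |
| green | 2.2 M | run made earlier |  |
| flask | 1.5 M |  | 2.0 h |

| run | time / min | ring / % | solid substrate / % |
|---|---|---|---|
| grey | 12.0 | 16.2 | 28.3 |
| grey | 20.0 | 27.6 | 0.8 |
| grey | 30.0 | 31.9 | 0.8 |
| grey | 60.0 | 29.9 | 0.2 |
| grey | 90.0 | 25.5 | 0 |
| green | 12.0 | 7.1 | 67.6 |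
| green | 20.0 | 12.8 | 48.2 |
| green | 30.0 | 20.6 | 23.9 |
| green | 60.0 | 28.7 | 0 |
| green | 90.0 | 26.5 | 0.4 |

(scatter of a reading: 0.5 percentage points)

- a species is counted by the solid substrate in it: one open dimer counts as two
- given per volume of solution although it is solid: solid substrate
- the numbers in the tables scatter with a standard deviation of 0.5 percentage points
- on the list of suspects stand: starting material -> ring; 2 starting material <-> open dimer; starting material <-> dormant form; ring -> over-reaction product; solid substrate <-> starting material
- at the start none of the solid substrate is in solution

1. time up to 2.0 h at which ring stands highest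
2. the amount of ring, in percent of the solid substrate charged, at that time
3. the first time at which ring reaches 15 %, in the same percent

I take the green run at 30.0 min, where 1.67 M has gone while 23.9 % of the charge is still left. This gives the mean dissolving rate r, which plays the part of a dosing rate in a semi-batch run. From it follows the clearing time T, the charge divided by r:

r = 0.0558 M/min

T = 17.9 min (grey), 39.4 min (green), 26.9 min (this flask)

While solid remains, ring in M matches in the two runs at the first reading: 0.162 M in grey and 0.156 M in green. This flask needs 0.225 M to reach 15 %, and interpolating the green readings puts that at 0.273 h, earlier than T, so I may use that curve.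

For the top I draw a straight line against T through the highest readings, 31.9 % in grey and 28.7 % in green:

top = 30.6 %, at 0.708 h

The link I doubt is r. The grey run at 12.0 min gives 0.0598 M/min, faster than my r, and T for this flask becomes 25.1 min. My reckoned top does not move, though, since on the line this flask still stands 0.417 of the way from grey to green. The two readings behind the time of the top lie 30.0 min apart, so I hold that time loosely.

The forecast, later than my top, says 31 % at 0.8 h and 15 % at 0.27 h, holding of the dissolving solid that “it is rate-limited rather than concentration-limited”.

The simulation gives 30.4 % at 0.798 h, and 15 % at 0.271 h.

    starting material → ring (k = 0.00120 /s)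
    2 starting material ⇌ open dimer (K = 4.40 /M, k = 0.00300 /M/s)
    starting material ⇌ dormant form (K = 2.90, k = 8.70 × 10⁻⁴ /s)
    ring → over-reaction product (k = 3.20 × 10⁻⁴ /s)
    solid substrate ⇌ starting material, rate k5*(cs5 - [starting material]) while solid is left; crystals form when [starting material] > cs5 (solubility = 1.10 M, k = 0.00110 /s)

In this flask, r leaves 55.4 % of the solid at 0.200 h, and the simulation has 52.3 %. A neighbouring flask charged with 0.38 M gets from r a reckoned T = 6.81 min, shorter than grey's, so it lies outside the span of the line. Extended that far, the line gives 33.6 %, and that neighbouring flask reaches 35.7 %.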